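**Retrosynthetic overview**
1. The side chain goes on last. The C5–C(sp2) bond comes from Suzuki–Miyaura coupling of a 5-bromo-2,3-dihydrobenzofuran with an (E)-3-hydroxypropenylboronate, because a cinnamyl alcohol would not survive an anode.
2. Ring C (the dihydrofuran) is the only ring built; rings A and B are bought. The O1–C2 bond forms by anodic oxidation of the ring A benzylic CH2 of an enantiopure 1,2-diarylpropane. The ring B MOM-ether oxygen is the internal nucleophile, and C3 directs C2 (trans).
3. The C3–C3a bond forms by invertive displacement of a secondary tosylate by a ring B diarylcuprate.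
4. The tosylate comes from (S)-propylene oxide, the sole source of chirality, and the ring A Grignard reagent. The cuprate comes from 2,4-dibromo-6-methoxyphenol.

Assumption: 2,4-dibromo-6-methoxyphenol, (S)-propylene oxide and the pinacol ester of (E)-3-hydroxyprop-1-enylboronic acid are catalogue compounds, and the quoted potentials are estimates against SCE.

**Route**

Step 1
Reactants: 1 4-bromo-1,2-dimethoxybenzene; 2 (S)-propylene oxide
Product: 4 (2S)-1-(3,4-dimethoxyphenyl)propan-2-ol, via 3,4-dimethoxyphenylmagnesium bromide 3 (not isolated)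
Conditions: Mg, THF, reflux; CuBr·SMe2 (10 mol%), 2 (1.2 equiv), −30 → 0 °C; H2O quench
Reagents that add atoms: none
Why: Copper-catalysed Grignard opening of a terminal epoxide is an SN2 attack at the unsubstituted CH2, so the stereocentre of 2 is untouched and is carried into 4 as S.

Step 2
Reactants: 4 (2S)-1-(3,4-dimethoxyphenyl)propan-2-ol
Product: 5 (2S)-1-(3,4-dimethoxyphenyl)propan-2-yl 4-methylbenzenesulfonate
Conditions: TsCl (1.3 equiv), Et3N (2 equiv), DMAP (10 mol%), CH2Cl2, 0 °C → rt
Reagents that add atoms: TsCl, Cc1ccc(cc1)S(=O)(=O)Cl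
Why: O-Sulfonylation forms only an O–S bond, so the C–O bond and the S configuration are retained, and a sulfonate (unlike an iodide) is displaced by cuprates without radical scrambling.

Step 3
Reactants: 6 2,4-dibromo-6-methoxyphenol
Product: 7 1,5-dibromo-3-methoxy-2-(methoxymethoxy)benzene
Conditions: MOMCl (1.3 equiv), iPr2NEt (1.6 equiv), CH2Cl2, 0 °C → rt
Reagents that add atoms: MOMCl, COCCl
Why: This is a standard O-alkylation of a phenol with no stereocentre involved; the MOM group later directs the Br/Li exchange to the ortho bromine and leaves as an electrofuge at the anode.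

Step 4
Reactants: 7 1,5-dibromo-3-methoxy-2-(methoxymethoxy)benzene; 5 (2S)-1-(3,4-dimethoxyphenyl)propan-2-yl 4-methylbenzenesulfonate
Product: 10 5-bromo-1-[(2R)-1-(3,4-dimethoxyphenyl)propan-2-yl]-3-methoxy-2-(methoxymethoxy)benzene, via aryllithium 8 (not isolated), via lithium diarylcuprate 9 (not isolated)
Conditions: 7 (2.4 equiv), tBuLi (4.8 equiv), Et2O, −78 °C; CuBr·SMe2 (1.2 equiv), −78 → −30 °C; 5 (1.0 equiv), −30 → 0 °C, 16 h; aq. work-up
Reagents that add atoms: none
Why: Chelation-directed Br/Li exchange ortho to OMOM (the second tBuLi destroys tBuBr, so no competing alkyl halide remains) and Gilman cuprate formation are followed by SN2-type displacement of the secondary tosylate (inversion on going to trivalent copper, then retentive reductive elimination), which turns (S)-5 into (R)-10, the spatial arrangement of C3 in the target.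

Step 5
Reactants: 10 5-bromo-1-[(2R)-1-(3,4-dimethoxyphenyl)propan-2-yl]-3-methoxy-2-(methoxymethoxy)benzene
Product: 12 (2S,3S)-5-bromo-2-(3,4-dimethoxyphenyl)-7-methoxy-3-methyl-2,3-dihydro-1-benzofuran, via benzylic cation 11 (not isolated)
Conditions: undivided cell, graphite anode, Pt cathode, nBu4NPF6 (0.1 M), 2,6-lutidine (1.5 equiv), CH2Cl2/HFIP 3:1 (0.02 M), 2 mA cm−2, about 2.2 F mol−1 (stop at full conversion of 10), 0 °C
Reagents that add atoms: none
Why: Proposed new method: anodic dealkylative benzylic C(sp3)–H etherification, in which ring A (a 4-alkylveratrole, about +1.3 V) is oxidised before the brominated ring B (about +1.6 V, its OMOM group twisted out of conjugation by two ortho neighbours and therefore also more nucleophilic), lutidine deprotonates the radical cation at the only ring A benzylic position, the radical loses a second electron at once, and cation 11 is captured in a five-membered closure by the MOM-bearing oxygen, whose oxonium hands MeOCH2+ to HFIP while protons are reduced to H2 at the cathode; no free phenol is ever present, which matters because a phenol would be oxidised first and could lose the C3 stereocentre through an o-quinone methide; any benzylic HFIP ether formed by outside capture re-ionises in HFIP and feeds the same closure, and the buffer keeps any E1 alkene from being reprotonated, so that leak costs yield (achiral benzofuran) but not ee; the C3 methyl group sends ring A to the opposite face of the forming envelope (the trans isomer is also the thermodynamic one), which sets C2 as S; the closest known reaction types are anodic benzylic C–H alkoxylation and hexafluoroisopropoxylation by the electron–proton–electron sequence, DDQ-mediated oxidative cyclisation at electron-rich benzylic C–H bonds, and dealkylative ring closure of aryl alkyl ethers onto carbon electrophiles.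

Step 6
Reactants: 12 (2S,3S)-5-bromo-2-(3,4-dimethoxyphenyl)-7-methoxy-3-methyl-2,3-dihydro-1-benzofuran; 13 (E)-3-(4,4,5,5-tetramethyl-1,3,2-dioxaborolan-2-yl)prop-2-en-1-ol
Product: 14 (E)-3-[(2S,3S)-2-(3,4-dimethoxyphenyl)-7-methoxy-3-methyl-2,3-dihydro-1-benzofuran-5-yl]prop-2-en-1-ol
Conditions: 13 (1.5 equiv), Pd(OAc)2 (3 mol%), SPhos (6 mol%), K3PO4 (3 equiv), THF/H2O 10:1, 60 °C
Reagents that add atoms: none
Why: Suzuki–Miyaura coupling (oxidative addition of the aryl bromide to zerovalent palladium, transmetalation, reductive elimination) keeps the E geometry of the alkenylboronate, tolerates the free alcohol, and touches neither C2 nor C3, which carry no acidic hydrogen.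

**Compound list**
1 | 4-bromo-1,2-dimethoxybenzene (4-bromoveratrole) | COc1ccc(Br)cc1OC | starting material
2 | (S)-propylene oxide, (2S)-2-methyloxirane | C[C@H]1CO1 | starting material
3 | 3,4-dimethoxyphenylmagnesium bromide | COc1ccc([Mg]Br)cc1OC | intermediate
4 | (2S)-1-(3,4-dimethoxyphenyl)propan-2-ol | C[C@H](O)Cc1ccc(OC)c(OC)c1 | intermediate
5 | (2S)-1-(3,4-dimethoxyphenyl)propan-2-yl 4-methylbenzenesulfonate | C[C@H](OS(=O)(=O)c1ccc(C)cc1)Cc1ccc(OC)c(OC)c1 | intermediate
6 | 2,4-dibromo-6-methoxyphenol | COc1cc(Br)cc(Br)c1O | starting material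
7 | 1,5-dibromo-3-methoxy-2-(methoxymethoxy)benzene | COCOc1c(Br)cc(Br)cc1OC | intermediate
8 | [5-bromo-3-methoxy-2-(methoxymethoxy)phenyl]lithium | COCOc1c([Li])cc(Br)cc1OC | intermediate
9 | lithium bis[5-bromo-3-methoxy-2-(methoxymethoxy)phenyl]cuprate | [Li+].COCOc1c([Cu-]c2cc(Br)cc(OC)c2OCOC)cc(Br)cc1OC | intermediate
10 | 5-bromo-1-[(2R)-1-(3,4-dimethoxyphenyl)propan-2-yl]-3-methoxy-2-(methoxymethoxy)benzene | C[C@@H](c1cc(Br)cc(OC)c1OCOC)Cc1ccc(OC)c(OC)c1 | intermediate
11 | 2-[5-bromo-3-methoxy-2-(methoxymethoxy)phenyl]-1-(3,4-dimethoxyphenyl)propan-1-ylium, C2 arrangement as in 10 | C[C@@H](c1cc(Br)cc(OC)c1OCOC)[CH+]c1ccc(OC)c(OC)c1 | intermediate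
12 | (2S,3S)-5-bromo-2-(3,4-dimethoxyphenyl)-7-methoxy-3-methyl-2,3-dihydro-1-benzofuran (trans) | COc1ccc([C@H]2Oc3c(OC)cc(Br)cc3[C@@H]2C)cc1OC | intermediate
13 | (E)-3-(4,4,5,5-tetramethyl-1,3,2-dioxaborolan-2-yl)prop-2-en-1-ol | OC/C=C/B1OC(C)(C)C(C)(C)O1 | starting material
14 | (E)-3-[(2S,3S)-2-(3,4-dimethoxyphenyl)-7-methoxy-3-methyl-2,3-dihydro-1-benzofuran-5-yl]prop-2-en-1-ol | COc1ccc([C@H]2Oc3c(OC)cc(/C=C/CO)cc3[C@@H]2C)cc1OC | target

**Step count**
- Total step count: 6.
- Longest linear sequence: 5 (steps 1, 2, 4, 5, 6). Step 3 is the side branch.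

**Three steps most likely to fail**

Step 5 (the proposed new step).
- Risks: E1 loss of the C3 hydrogen from 11 to give an α-methylstilbene and then the benzofuran, over-oxidation of 12, and slow capture by the ether oxygen.
- The fallback sets out from 10 and comes back at 12, using known chemistry only. DDQ (1.1 equiv) in AcOH at rt carries out the established hydride-abstraction acetoxylation of p-alkoxy-activated benzylic positions. This gives (1RS,2S)-2-[5-bromo-3-methoxy-2-(methoxymethoxy)phenyl]-1-(3,4-dimethoxyphenyl)propyl acetate F1.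
- Catalytic HCl in MeOH/CH2Cl2 (0 °C → rt) then removes the MOM group and ionises the acetate. The free phenol closes the ring by SN1 etherification to the trans compound 12. The mixed C1 configuration of the acetate does not matter because the closure passes through the planar cation.

Step 4.
- Risks: E2 elimination of 5 to the conjugated propenylarene, sluggish transfer of an ortho-substituted aryl group to a secondary carbon, and aryl-assisted ionisation of 5.
- The fallback sets out from 7 and comes back at 10. It moves the stereodefining displacement to a far more reactive electrophile that cannot give a styrene. Cuprate 9, made as in step 4, is added at −78 °C to bought ethyl (S)-2-(trifluoromethylsulfonyloxy)propanoate (from ethyl L-lactate). The known invertive cuprate displacement of an α-sulfonyloxy ester gives ethyl (2S)-2-[5-bromo-3-methoxy-2-(methoxymethoxy)phenyl]propanoate F2.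
- iBu2AlH (2.5 equiv, CH2Cl2, −78 → 0 °C) gives (2S)-2-[5-bromo-3-methoxy-2-(methoxymethoxy)phenyl]propan-1-ol F3.
- TsCl/Et3N gives (2S)-2-[5-bromo-3-methoxy-2-(methoxymethoxy)phenyl]propyl 4-methylbenzenesulfonate F4.
- Li2CuCl4-catalysed coupling of this primary tosylate with Grignard reagent 3 (THF, −20 → 0 °C) leaves the stereocentre untouched and delivers 10.

Step 6.
- Risks: protodeboronation of 13 and slow oxidative addition of the electron-rich bromide.
- The fallback sets out from 12 and comes back at 14. A Heck reaction with methyl acrylate (Pd(OAc)2, P(o-tol)3, Et3N, DMF, 100 °C) gives methyl (E)-3-[(2S,3S)-2-(3,4-dimethoxyphenyl)-7-methoxy-3-methyl-2,3-dihydro-1-benzofuran-5-yl]prop-2-enoate F5.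
- 1,2-Reduction with iBu2AlH (2.2 equiv, CH2Cl2, −78 °C) then gives 14.

**Further compounds**
F1 | step 5 | (1RS,2S)-2-[5-bromo-3-methoxy-2-(methoxymethoxy)phenyl]-1-(3,4-dimethoxyphenyl)propyl acetate | C[C@@H](c1cc(Br)cc(OC)c1OCOC)C(OC(C)=O)c1ccc(OC)c(OC)c1
F2 | step 4 | ethyl (2S)-2-[5-bromo-3-methoxy-2-(methoxymethoxy)phenyl]propanoate | C[C@@H](c1cc(Br)cc(OC)c1OCOC)C(=O)OCC
F3 | step 4 | (2S)-2-[5-bromo-3-methoxy-2-(methoxymethoxy)phenyl]propan-1-ol | C[C@@H](c1cc(Br)cc(OC)c1OCOC)CO
F4 | step 4 | (2S)-2-[5-bromo-3-methoxy-2-(methoxymethoxy)phenyl]propyl 4-methylbenzenesulfonate | C[C@@H](c1cc(Br)cc(OC)c1OCOC)COS(=O)(=O)c1ccc(C)cc1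
F5 | step 6 | methyl (E)-3-[(2S,3S)-2-(3,4-dimethoxyphenyl)-7-methoxy-3-methyl-2,3-dihydro-1-benzofuran-5-yl]prop-2-enoate | COc1ccc([C@H]2Oc3c(OC)cc(/C=C/C(=O)OC)cc3[C@@H]2C)cc1OC
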